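(All runs are calculated from invented constants, noise included.)

- At 3.0 d, gamma and theta will have stood longer than the 48.0 h of the runs so far, so I first asked whether the readings had stopped moving by then, and what split they had reached.

| flask | D | L | remark | time |
|---|---|---|---|---|
| north-west | 0.037 M | 0.10 mM | run made earlier |  |
| north-east | 0.11 M | 0.10 mM | run made earlier |  |
| south-east | 0.24 M | 0.10 mM | run made earlier |  |
| north | 0.050 M | 0.058 mM | run made earlier |  |
| gamma | 0.050 M | 0.10 mM |  | 3.0 d |
| theta | 0.20 M | 0.060 mM |  | 3.0 d |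

- north-west (time / h: E / %, J / %, D / %): 4.00: 8.1, 6.8, 84.6; 8.00: 12.0, 10.4, 76.9; 15.0: 16.0, 14.2, 70.2; 25.0: 17.4, 16.5, 64.0; 48.0: 18.7, 17.7, 62.1
- north-east (time / h: E / %, J / %, D / %): 4.00: 5.9, 4.5, 88.2; 8.00: 7.0, 6.5, 86.5; 15.0: 8.2, 7.2, 86.5; 25.0: 7.1, 7.1, 85.5; 48.0: 7.2, 6.1, 85.8
- south-east (time / h: E / %, J / %, D / %): 4.00: 4.0, 3.7, 93.6; 8.00: 3.4, 3.4, 93.1; 15.0: 2.6, 3.1, 93.8; 25.0: 3.3, 2.9, 92.9; 48.0: 3.7, 4.5, 93.1
- north (time / h: E / %, J / %, D / %): 4.00: 4.8, 4.1, 91.5; 8.00: 6.5, 5.4, 87.7; 15.0: 8.2, 7.8, 84.6; 25.0: 8.7, 7.8, 83.2; 48.0: 9.3, 9.4, 83.0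

(each reading ± 0.5 percentage points)



1. which one finishes higher in share of E in all that became E or J ("neither" within 2 percentage points) (gamma / theta / neither)
2. share of E in all that became E or J, gamma
3. share of E in all that became E or J, theta

- I compared rates in the north-west run. Between 4.00 h and 8.00 h, E gained 3.9 percentage points and J 3.6 points; between 25.0 h and 48.0 h, they gained 1.3 points and 1.2 points. The gains shrank, but I saw no drift between them beyond the scatter.
- I therefore carried the end share, E/(E+J) over a run's last two readings (its selectivity), which is 51.4% in the north-west run, with a scatter of 0.71 points.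
- The north-west and north runs stalled at about 148 mol of product per mol of L. I reckoned E+J at 29.6% in gamma, inside the range of those two runs, and 4.44% in theta, below the 8.20% of the south-east run.
- Theta was the weak link, so I reforged it from the high-c(D) runs, using each run's full set of readings. The south-east run read 49.1% and the north-east run 53.0%, on either side of the end share. Pooled, they gave 51.7%. I committed to 51.4% for gamma and 51.7% for theta, a gap smaller than the margin, so neither.
- The forecast said 52% for gamma, 51.5% for theta and neither, holding that “Every run shows E and J forming almost equally”.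
- The flask gave 51.7% for gamma and 51.7% for theta, so the answer is neither.

    E ⇌ J (K = 0.935, k = 9.21 × 10⁻⁴ /s)
    D + L → X (k = 9.01 × 10⁻⁴ /M/s)
    D + L ⇌ E + L, rate k3*[D]*[L] forward; the back reaction follows from the equilibrium constant (K = 1.28, k = 0.143 /M/s)

- In gamma, the half-life of E passing into J, forward rate alone, is 0.21 h, far shorter than the 0.56 d of D passing into E, forward rate alone and with concentrations as charged, and the share of E stands at the 51.7% that the E, J equilibrium gives (thermodynamic control). With 71% of D left in gamma, the end share 51.4% gives E as 15.1%, and the flask holds 15.1%; in the flask with gamma's D but 4.0 × 10⁻⁴ M of L, 30% of D is left, so the end share gives J as 34.0%, and that flask holds 33.3%.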